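## Structural features

The target is (2S)-7-hydroxy-2-[4-(geranyloxy)phenyl]chroman-4-one, the 4'-O-geranyl ether of liquiritigenin. A resorcinol-derived ring A (C4a–C8a, free OH at C7, para to C4a) is fused to a dihydro-γ-pyranone ring C (O1, C2, C3, C4, C4a, C8a), and C2 carries a para-disubstituted phenyl ring B with a (2E)-geranyl ether at C4'. C2 is the only stereocentre: it is benzylic, bonded to O1, S-configured, and has no neighbouring stereocentre. It is labile in two ways: base opens ring C by E1cB cleavage of C2–O1 through the C3 enolate (retro-oxa-Michael, racemising on re-closure), and acid can ionise C2–O1 because ring B is a para-alkoxyphenyl donor. The geranyl aryl ether is an acid-labile allylic ether with two isolated trisubstituted alkenes, which rules out hydrogenation, strong Brønsted or Lewis acids, electrophilic halogen and prolonged strong heating. The 7-OH is a vinylogous acid (para to the C4 carbonyl) and must be freed at the end without base. The skeleton is easy; the real difficulty is to create the C2 configuration late, irreversibly and under near-neutral conditions. The key step exploits the fact that ring C is the 2,3-dihydro form of a flat, weakly aromatic γ-pyrone whose C2=C3 bond is the only electron-poor alkene in the molecule.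

## Logic of the disconnections

12 ⇒ 11. The O–Si bond on the C7 oxygen is cut. The 7-OH would consume the hydride catalyst of the key step, so it is carried as a silyl ether. Nothing is gained in skeleton. The forward cleavage must run without base (a phenoxide or C3 enolate opens ring C) and without acid strong enough to ionise the allylic ether.

11 ⇒ 9 (through 10). The C2–H bond, and with it the C3–H bond, is cut, tracing the saturated C2–C3 unit back to the C2=C3 bond of the planar γ-pyrone in 9. This is the key disconnection; in one sentence, the route is the enantioselective copper hydride 1,4-reduction of 9. The cut removes the only stereocentre and the only labile site, and 9 is achiral, flat and indifferent to the bases, amines and nucleophiles needed to build the skeleton. The forward step must deliver hydride to the Re face of C2 only, add 1,4 and not 1,2, leave the two isolated alkenes alone, and hold the enolate as 10 so that ring C cannot open.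

9 ⇒ 8. The O–Si bond is cut again. Silylation of the single hydroxyl of 8 only has to be complete.

8 ⇒ 4 + 5 (through 6 and 7). Three bonds of ring C are cut at once: C4–C4a, C3–C4 and O1–C2, with C4 supplied as a one-carbon carbonyl unit. This dissolves ring C into an aryl alkyne (ring B plus C2 and C3) and a resorcinol carrying iodine at the future C4a, ortho to the oxygen that becomes O1 and para to the one that becomes the 7-OH. Convergence is high and the conditions are mild toward the geranyl ether. Carbonylation must outrun direct alkynylation of 5, and the ring must close in the six-membered mode, which the amine adduct 7 enforces.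

4 ⇒ 3. The C≡C bond is cut back to the formyl carbon (one-carbon homologation). An aldehyde is the cheapest handle on ring B. The homologation must be mild enough to leave the allylic ether alone.

3 ⇒ 1 + 2. The O–C1 bond of the geranyl ether is cut. Putting the chain on a small, robust phenol first avoids any late differentiation of the two phenolic oxygens. O-alkylation must proceed without allylic transposition so that the 2E alkene of 2 is carried through.

## Other disconnections considered

Alternative 1: Cut O1–C2. The forward key step is the 6-endo-trig intramolecular oxa-Michael addition of the 2'-hydroxyl of chalcone A1, the aldol condensation product of 3. This is the first idea and the shortest on paper. The chosen plan is preferred on mechanism: the addition is reversible through the C3 enolate, so C2 would be formed in the same manifold that racemises it. On structure, A1 has only one ortho-hydroxyl, so the equilibrium is not expected to lie far on the ring-closed side. Highly enantioselective variants need an extra activating ester group on C3, whose later removal by acid and heat conflicts with the geranyl ether and the C2–O1 bond, so the apparent step advantage is lost.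

Alternative 2: Cut C2–C1' (ring C to ring B). The forward key step is the enantioselective conjugate addition of arylboronic acid A2 to the 2-unsubstituted chromone A3 with Pd(OCOCF3)2 and a chiral pyridine–oxazoline ligand, which would give 11 directly. On step economy this plan is about two steps shorter than the chosen one. It is not chosen because it is the established catalytic entry to this ring system and so is not an unconventional disconnection. It also carries the sensitive chain into the stereo-defining step: cationic divalent palladium is Lewis acidic and alkenophilic toward an allylic aryl ether and two alkenes, A2 is an electron-rich boronic acid prone to protodeboronation in warm aqueous medium, and the O-bound palladium enolate can expel the aryloxide. In the chosen plan the nucleophile is hydride, and its catalyst ignores isolated alkenes.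

Alternative 3: Cut C4–C4a. The forward key step is the intramolecular Friedel–Crafts acylation of the (3S)-3-aryloxy acid A4 at the ring position para to the silyloxy group. The chosen plan is preferred on structure: the C–O stereocentre of A4 would have to be made by SN2 etherification at a para-alkoxybenzylic carbinol, where SN1 leakage erodes configuration. On mechanism, the acylation needs a strong Brønsted or Lewis acid, which would ionise both the geranyl ether and the doubly activated benzylic C–O bond of A4. It is also longer (carbinol, etherification, activation, cyclisation, deprotection).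

Key step: step 5

Assumption: the ligand antipode that sends hydride to the Re face of C2 is taken to be (S)-DTBM-SEGPHOS by analogy with cyclic β,β-disubstituted enones; if the first run shows the opposite sense, (R)-DTBM-SEGPHOS is used with no other change.

## Route

Step 1
Reactants: 1 4-hydroxybenzaldehyde; 2 geranyl bromide, (2E)-1-bromo-3,7-dimethylocta-2,6-diene
Product: 3 4-[(2E)-3,7-dimethylocta-2,6-dien-1-yloxy]benzaldehyde
Conditions: K2CO3, acetone, reflux
Reagents that add atoms: none
Why: Williamson ether synthesis: the phenoxide of 1 displaces the primary allylic bromide of 2 by SN2, so the 2E geometry of 2 is carried over; the aldehyde is inert to K2CO3.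

Step 2
Reactants: 3 4-[(2E)-3,7-dimethylocta-2,6-dien-1-yloxy]benzaldehyde
Product: 4 1-ethynyl-4-[(2E)-3,7-dimethylocta-2,6-dien-1-yloxy]benzene
Conditions: Ohira–Bestmann reagent, K2CO3, MeOH, rt
Reagents that add atoms: Ohira–Bestmann reagent, dimethyl (1-diazo-2-oxopropyl)phosphonate, COP(=O)(OC)C(=[N+]=[N-])C(C)=O
Why: Seyferth–Gilbert homologation in the Ohira–Bestmann variant: methanolysis of the reagent gives the diazomethylphosphonate anion, which adds to the aldehyde, loses dimethyl phosphate and N2, and rearranges by 1,2-hydride shift to the terminal alkyne. K2CO3 in methanol should leave the geranyl ether untouched.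

Step 3
Reactants: 4 1-ethynyl-4-[(2E)-3,7-dimethylocta-2,6-dien-1-yloxy]benzene; 5 4-iodobenzene-1,3-diol (4-iodoresorcinol)
Product: 8 7-hydroxy-2-{4-[(2E)-3,7-dimethylocta-2,6-dien-1-yloxy]phenyl}-4H-chromen-4-one, via ynone 6 (not isolated), via enaminone 7 (not isolated)
Conditions: PdCl2(PPh3)2 (5 mol%), CO (1 atm), Et2NH, 50 °C
Reagents that add atoms: carbon monoxide, [C-]#[O+]
Why: Carbonylative Sonogashira annulation of an ortho-iodophenol: oxidative addition of the C–I bond of 5 to zerovalent palladium, CO insertion and alkynylation with 4 should give ynone 6, to which diethylamine adds to give enaminone 7. The ortho-hydroxyl then attacks the β-carbon of 7 in an addition–elimination that can only close the six-membered γ-pyrone. The iodine-bearing carbon of 5 becomes C4a, its ortho-OH becomes O1 and its para-OH becomes the 7-OH.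

Step 4
Reactants: 8 7-hydroxy-2-{4-[(2E)-3,7-dimethylocta-2,6-dien-1-yloxy]phenyl}-4H-chromen-4-one
Product: 9 7-(tert-butyldimethylsilyloxy)-2-{4-[(2E)-3,7-dimethylocta-2,6-dien-1-yloxy]phenyl}-4H-chromen-4-one
Conditions: TBSCl, imidazole, DMF, rt
Reagents that add atoms: tert-butyldimethylsilyl chloride (TBSCl), CC(C)(C)[Si](C)(C)Cl
Why: Imidazole-mediated silylation of the only hydroxyl group; the TBS ether removes the acidic proton that would quench the copper hydride and should make the substrate soluble in toluene.

Step 5
Reactants: 9 7-(tert-butyldimethylsilyloxy)-2-{4-[(2E)-3,7-dimethylocta-2,6-dien-1-yloxy]phenyl}-4H-chromen-4-one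
Product: 11 (2S)-7-(tert-butyldimethylsilyloxy)-2-{4-[(2E)-3,7-dimethylocta-2,6-dien-1-yloxy]phenyl}-2,3-dihydro-4H-chromen-4-one, via enol silane 10 (not isolated)
Conditions: Cu(OAc)2·H2O (5 mol%), (S)-DTBM-SEGPHOS (5.5 mol%), (EtO)2MeSiH (3 equiv), toluene, 0 °C to rt; then AcOH, THF–H2O, 0 °C
Reagents that add atoms: none
Why: Cu(OAc)2 and the silane give a bisphosphine-ligated hydride of monovalent copper, which binds the C2=C3 bond of the γ-pyrone and transfers hydride to C2 in a four-centre hydrocupration; the O-bound copper enolate then undergoes σ-bond metathesis with Si–H to release enol silane 10 and regenerate Cu–H. The closest known reaction type is the ligated-CuH asymmetric conjugate reduction (1,4-hydrosilylation) of β,β-disubstituted cyclic enones and of 2-substituted chromones, applied here to a 2-aryl member. No ring is closed: the flat ring C is dearomatised to its 2,3-dihydro form. C2 is the only new stereocentre and is set by the catalyst alone; the axially chiral ligand distinguishes the two faces of the planar substrate through the contrast between the exocyclic ring B on C2 and the in-ring O1, so that hydride should arrive on the Re face of C2 and give 2S. Chemoselectivity is secured by the substrate, since C2=C3 is the only polarised alkene and the isolated trisubstituted alkenes, the aryl ethers and the silyl ether are inert to copper hydride. 1,4- over 1,2-addition is favoured because C3 is unsubstituted and the C4 carbonyl is a vinylogous ester, and leaving out any alcohol additive keeps the product as 10, which can neither be reduced further nor open ring C by β-elimination of the aryloxide. Cold aqueous acetic acid then protonates C3 (no stereocentre) and should leave the aryl TBS ether and the geranyl ether intact, giving 11.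

Step 6
Reactants: 11 (2S)-7-(tert-butyldimethylsilyloxy)-2-{4-[(2E)-3,7-dimethylocta-2,6-dien-1-yloxy]phenyl}-2,3-dihydro-4H-chromen-4-one
Product: 12 (2S)-7-hydroxy-2-{4-[(2E)-3,7-dimethylocta-2,6-dien-1-yloxy]phenyl}-2,3-dihydro-4H-chromen-4-one
Conditions: KHF2, MeOH, rt
Reagents that add atoms: none
Why: Bifluoride cleaves the phenolic Si–O bond selectively; the weakly acidic medium builds up neither phenoxide nor C3 enolate, so ring C should not open and the C2 configuration should be retained, and it is too weak an acid to ionise the geranyl ether.

## Compound list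

1 | 4-hydroxybenzaldehyde | O=Cc1ccc(O)cc1 | starting material
2 | geranyl bromide, (2E)-1-bromo-3,7-dimethylocta-2,6-diene | CC(C)=CCC/C(C)=C/CBr | starting material
3 | 4-[(2E)-3,7-dimethylocta-2,6-dien-1-yloxy]benzaldehyde | CC(C)=CCC/C(C)=C/COc1ccc(C=O)cc1 | intermediate
4 | 1-ethynyl-4-[(2E)-3,7-dimethylocta-2,6-dien-1-yloxy]benzene | CC(C)=CCC/C(C)=C/COc1ccc(C#C)cc1 | intermediate
5 | 4-iodobenzene-1,3-diol (4-iodoresorcinol) | Oc1ccc(I)c(O)c1 | starting material
6 | 1-(2,4-dihydroxyphenyl)-3-{4-[(2E)-3,7-dimethylocta-2,6-dien-1-yloxy]phenyl}prop-2-yn-1-one (ynone) | CC(C)=CCC/C(C)=C/COc1ccc(C#CC(=O)c2ccc(O)cc2O)cc1 | intermediate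
7 | 3-(diethylamino)-1-(2,4-dihydroxyphenyl)-3-{4-[(2E)-3,7-dimethylocta-2,6-dien-1-yloxy]phenyl}prop-2-en-1-one (enaminone; enamine C=C geometry not defined) | CC(C)=CCC/C(C)=C/COc1ccc(C(=CC(=O)c2ccc(O)cc2O)N(CC)CC)cc1 | intermediate
8 | 7-hydroxy-2-{4-[(2E)-3,7-dimethylocta-2,6-dien-1-yloxy]phenyl}-4H-chromen-4-one | CC(C)=CCC/C(C)=C/COc1ccc(-c2cc(=O)c3ccc(O)cc3o2)cc1 | intermediate
9 | 7-(tert-butyldimethylsilyloxy)-2-{4-[(2E)-3,7-dimethylocta-2,6-dien-1-yloxy]phenyl}-4H-chromen-4-one | CC(C)=CCC/C(C)=C/COc1ccc(-c2cc(=O)c3ccc(O[Si](C)(C)C(C)(C)C)cc3o2)cc1 | intermediate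
10 | (2S)-7-(tert-butyldimethylsilyloxy)-4-[diethoxy(methyl)silyloxy]-2-{4-[(2E)-3,7-dimethylocta-2,6-dien-1-yloxy]phenyl}-2H-chromene (enol silane) | CC(C)=CCC/C(C)=C/COc1ccc([C@@H]2C=C(O[Si](C)(OCC)OCC)c3ccc(O[Si](C)(C)C(C)(C)C)cc3O2)cc1 | intermediate
11 | (2S)-7-(tert-butyldimethylsilyloxy)-2-{4-[(2E)-3,7-dimethylocta-2,6-dien-1-yloxy]phenyl}-2,3-dihydro-4H-chromen-4-one | CC(C)=CCC/C(C)=C/COc1ccc([C@@H]2CC(=O)c3ccc(O[Si](C)(C)C(C)(C)C)cc3O2)cc1 | intermediate
12 | (2S)-7-hydroxy-2-{4-[(2E)-3,7-dimethylocta-2,6-dien-1-yloxy]phenyl}-2,3-dihydro-4H-chromen-4-one | CC(C)=CCC/C(C)=C/COc1ccc([C@@H]2CC(=O)c3ccc(O)cc3O2)cc1 | target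

## Step count and least certain steps

Total: 6 steps. Longest linear sequence: 6 steps (1 → 3 → 4 → 8 → 9 → 11 → 12); 2 and 5 enter as purchased materials.

Step 5 (key step). The most likely failures are slow hydride transfer, because the enone is deactivated by donation from O1, the 7-oxygen and the 4'-alkoxyaryl group; insufficient discrimination between the two faces of C2; and over-reduction at C4 or ring opening if the enolate is not held as the enol silane. The fallback replaces asymmetric induction by resolution and sets out from 3. Claisen–Schmidt condensation of 3 with 2,4-dihydroxyacetophenone (KOH, EtOH, rt) should give the chalcone F1, which has the same structure as A1. Heating F1 with NaOAc in EtOH should close it to the racemic flavanone F2. Kinetic resolution of F2 by asymmetric transfer hydrogenation with RhCl(Cp*)[(R,R)-TsDPEN] (HCO2H/Et3N, EtOAc, rt, stopped near half conversion) should reduce the 2R enantiomer to the cis-(2R,4R)-flavan-4-ol F3 and leave the 2S ketone, by the usual facial preference of these catalysts and hydride delivery anti to ring B. Chromatographic separation from F3 then returns the route at 12, at the cost of at most half the material.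

Step 3. The most likely failures are direct alkynylation of 5 without CO uptake followed by five-membered closure to a benzofuran, capture of the acylpalladium intermediate by diethylamine, and ionisation of the allylic aryl ether by zerovalent palladium. The fallback forms the ynone by polar addition, without palladium or CO, and sets out from 4. Deprotonation of 4 (n-BuLi, THF, −78 °C) and addition to 2,4-bis(tert-butyldimethylsilyloxy)benzaldehyde F4 (made from 2,4-dihydroxybenzaldehyde with TBSCl and imidazole) should give the propargylic alcohol F5. Oxidation with MnO2 in CH2Cl2 should give the bis-silyl ynone F6, and diethylamine in EtOH should add to it to give the enaminone F7. Removing both silyl groups from F7 (TBAF, AcOH, THF) liberates 7, which cyclises with loss of diethylamine, so the route is rejoined at 8.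

Step 6. The most likely failure is partial loss of configuration at C2 through opening and re-closure of ring C if phenoxide accumulates, or slow cleavage that forces longer exposure. The fallback drops the isolated protecting group and the fluoride step and sets out from 8. Under the conditions of step 5 with a larger excess of (EtO)2MeSiH, the first equivalent should silylate the phenol with loss of H2 (copper-catalysed dehydrogenative Si–O coupling) to give the aryl silyl ether F8. F8 is then reduced as in step 5 to the bis-silyl compound F9, and cold aqueous acetic acid hydrolyses both Si–O bonds, so the route is rejoined at 12 without passing through 9, 10 or 11.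

## Further compounds

F1 | step 5 | (2E)-1-(2,4-dihydroxyphenyl)-3-{4-[(2E)-3,7-dimethylocta-2,6-dien-1-yloxy]phenyl}prop-2-en-1-one | CC(C)=CCC/C(C)=C/COc1ccc(/C=C/C(=O)c2ccc(O)cc2O)cc1
F2 | step 5 | racemic 7-hydroxy-2-{4-[(2E)-3,7-dimethylocta-2,6-dien-1-yloxy]phenyl}-2,3-dihydro-4H-chromen-4-one | CC(C)=CCC/C(C)=C/COc1ccc(C2CC(=O)c3ccc(O)cc3O2)cc1
F3 | step 5 | (2R,4R)-2-{4-[(2E)-3,7-dimethylocta-2,6-dien-1-yloxy]phenyl}-3,4-dihydro-2H-chromene-4,7-diol (cis) | CC(C)=CCC/C(C)=C/COc1ccc([C@H]2C[C@@H](O)c3ccc(O)cc3O2)cc1
F4 | step 3 | 2,4-bis(tert-butyldimethylsilyloxy)benzaldehyde | CC(C)(C)[Si](C)(C)Oc1ccc(C=O)c(O[Si](C)(C)C(C)(C)C)c1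
F5 | step 3 | racemic 1-[2,4-bis(tert-butyldimethylsilyloxy)phenyl]-3-{4-[(2E)-3,7-dimethylocta-2,6-dien-1-yloxy]phenyl}prop-2-yn-1-ol | CC(C)=CCC/C(C)=C/COc1ccc(C#CC(O)c2ccc(O[Si](C)(C)C(C)(C)C)cc2O[Si](C)(C)C(C)(C)C)cc1
F6 | step 3 | 1-[2,4-bis(tert-butyldimethylsilyloxy)phenyl]-3-{4-[(2E)-3,7-dimethylocta-2,6-dien-1-yloxy]phenyl}prop-2-yn-1-one | CC(C)=CCC/C(C)=C/COc1ccc(C#CC(=O)c2ccc(O[Si](C)(C)C(C)(C)C)cc2O[Si](C)(C)C(C)(C)C)cc1
F7 | step 3 | 1-[2,4-bis(tert-butyldimethylsilyloxy)phenyl]-3-(diethylamino)-3-{4-[(2E)-3,7-dimethylocta-2,6-dien-1-yloxy]phenyl}prop-2-en-1-one (enamine C=C geometry not defined) | CC(C)=CCC/C(C)=C/COc1ccc(C(=CC(=O)c2ccc(O[Si](C)(C)C(C)(C)C)cc2O[Si](C)(C)C(C)(C)C)N(CC)CC)cc1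
F8 | step 6 | 7-[diethoxy(methyl)silyloxy]-2-{4-[(2E)-3,7-dimethylocta-2,6-dien-1-yloxy]phenyl}-4H-chromen-4-one | CC(C)=CCC/C(C)=C/COc1ccc(-c2cc(=O)c3ccc(O[Si](C)(OCC)OCC)cc3o2)cc1
F9 | step 6 | (2S)-4,7-bis[diethoxy(methyl)silyloxy]-2-{4-[(2E)-3,7-dimethylocta-2,6-dien-1-yloxy]phenyl}-2H-chromene | CC(C)=CCC/C(C)=C/COc1ccc([C@@H]2C=C(O[Si](C)(OCC)OCC)c3ccc(O[Si](C)(OCC)OCC)cc3O2)cc1
A1 | alternative 1 | (2E)-1-(2,4-dihydroxyphenyl)-3-{4-[(2E)-3,7-dimethylocta-2,6-dien-1-yloxy]phenyl}prop-2-en-1-one | CC(C)=CCC/C(C)=C/COc1ccc(/C=C/C(=O)c2ccc(O)cc2O)cc1
A2 | alternative 2 | {4-[(2E)-3,7-dimethylocta-2,6-dien-1-yloxy]phenyl}boronic acid | CC(C)=CCC/C(C)=C/COc1ccc(B(O)O)cc1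
A3 | alternative 2 | 7-(tert-butyldimethylsilyloxy)-4H-chromen-4-one | CC(C)(C)[Si](C)(C)Oc1ccc2c(c1)occc2=O
A4 | alternative 3 | (3S)-3-[3-(tert-butyldimethylsilyloxy)phenoxy]-3-{4-[(2E)-3,7-dimethylocta-2,6-dien-1-yloxy]phenyl}propanoic acid | CC(C)=CCC/C(C)=C/COc1ccc([C@H](CC(=O)O)Oc2cccc(O[Si](C)(C)C(C)(C)C)c2)cc1
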